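**Retrosynthetic overview**

- Feature: ring A is a pentasubstituted benzene. Its C3(OH)–C4(prenyl)–C5(OMe)–C6(prenyl) edge is the four-carbon chain of a methyl acetoacetate prenylated at both the α- and the γ-carbon. The only unsubstituted ring carbon, C2, lies ortho to the phenol and can hold a CO2Me group that is later lost as CO2.
- Last disconnection: C2–H back to the C2 carboxylic acid and its methyl ester (decarboxylation, saponification).
- Key disconnection: the C6–C1 and C3–C2 bonds of ring A, by [4+2] cycloaddition and aromatisation between a doubly prenylated 1-methoxy-1-silyloxy-3-methoxy diene and methyl (E)-5-phenylpent-4-en-2-ynoate. Ring A is the only ring formed; the phenyl ring is bought in.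
- Diene from methyl acetoacetate and prenyl bromide (γ-prenylation, α-prenylation, O-methylation, silylation); ynoate from methyl propiolate and (E)-β-bromostyrene by Sonogashira coupling.

Key step: step 6

Assumption: the target is achiral and its only stereo-element is the E stilbene alkene, which comes from isomerically pure (E)-β-bromostyrene and is not touched afterwards. Ring A is numbered C1 (styryl), C2 (H), C3 (OH), C4 (prenyl), C5 (OMe), C6 (prenyl); prenyl = 3-methylbut-2-enyl.

**Route**

Step 1
Reactants: 1 methyl acetoacetate; 2 prenyl bromide
Product: 3 methyl 7-methyl-3-oxooct-6-enoate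
Conditions: NaH, THF, 0 °C; n-BuLi, 0 °C; then 2, 0 °C to rt; 1 M HCl quench
Reagents that add atoms: none
Why: Weiler dianion alkylation, in which the sodium lithium dianion of the β-keto ester reacts with the primary allylic bromide only at the more basic γ-carbon, placing the prenyl group that becomes the C6 substituent of ring A.

Step 2
Reactants: 3 methyl 7-methyl-3-oxooct-6-enoate; 2 prenyl bromide
Product: 4 methyl 7-methyl-2-(3-methylbut-2-enyl)-3-oxooct-6-enoate (racemic)
Conditions: NaH (1 equiv), THF, 0 °C; then 2 (1 equiv), 0 °C to rt
Reagents that add atoms: none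
Why: C-alkylation of a β-keto ester sodium enolate (SN2 at the allylic bromide) places the second prenyl group on the α-carbon; the new C2 stereocentre forms racemic and is erased in step 3.

Step 3
Reactants: 4 methyl 7-methyl-2-(3-methylbut-2-enyl)-3-oxooct-6-enoate
Product: 5 methyl (2E)-3-methoxy-7-methyl-2-(3-methylbut-2-enyl)octa-2,6-dienoate
Conditions: NaH, THF/DMPU, 0 °C; Me2SO4, 0 °C to rt; chromatography to remove any 2Z isomer
Reagents that add atoms: dimethyl sulfate, COS(=O)(=O)OC
Why: O-alkylation of a dissociated β-keto ester enolate by a hard electrophile in a dipolar aprotic medium should win over C-methylation at the already substituted α-carbon, should favour the 2E enol ether (C4 methylene syn to the ester), and avoids acid that could cyclise the prenyl groups.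

Step 4
Reactants: 5 methyl (2E)-3-methoxy-7-methyl-2-(3-methylbut-2-enyl)octa-2,6-dienoate
Product: 6 [(3Z)-1,3-dimethoxy-7-methyl-2-(3-methylbut-2-enyl)octa-1,3,6-trienyl]oxy-trimethylsilane (ketene acetal geometry unassigned)
Conditions: LiN(i-Pr)2 (commercial solution), THF, −78 °C; Me3SiCl, −78 °C to rt; pentane, filtration, used crude under argon
Reagents that add atoms: chlorotrimethylsilane, C[Si](C)(C)Cl
Why: Kinetic γ-deprotonation of the β-methoxy enoate syn to the ester and O-silylation of the dienolate give the Brassard-type diene, and allylic 1,3-strain against the C1/C2 substituents should force the C4 chain outward (3Z).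

Step 5
Reactants: 7 methyl propiolate; 8 (E)-β-bromostyrene
Product: 9 methyl (E)-5-phenylpent-4-en-2-ynoate
Conditions: PdCl2(PPh3)2 (cat.), CuI (cat.), K2CO3, THF, 55 °C, slow addition of 7
Reagents that add atoms: none
Why: Sonogashira coupling of an alkenyl bromide with a terminal alkyne retains the E geometry, and the inorganic base avoids amine conjugate addition to the propiolate.

Step 6
Reactants: 6 [(3Z)-1,3-dimethoxy-7-methyl-2-(3-methylbut-2-enyl)octa-1,3,6-trienyl]oxy-trimethylsilane; 9 methyl (E)-5-phenylpent-4-en-2-ynoate
Product: 11 methyl 2-hydroxy-4-methoxy-3,5-bis(3-methylbut-2-enyl)-6-[(E)-2-phenylethenyl]benzoate, via silyl methyl ketal cycloadduct 10 (not isolated)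
Conditions: 6 (excess), toluene, 110 °C, sealed tube, argon; then THF, 1 M HCl, 0 °C, brief
Reagents that add atoms: none
Why: Diels–Alder benzannulation: the electron-rich 1,1,3-trioxygenated diene 6 adds through its s-cis conformer to the ester-activated triple bond of 9 (concerted but asynchronous, or Michael addition followed by ring closure, with the same outcome), joining diene C4 to the styryl-bearing β-carbon and the ketene acetal carbon to the α-carbon to give 10, whose silyl methyl ketal is cleaved by dilute acid to a cyclohexa-2,5-dienone that tautomerises to the phenol. The closest known reaction type is the cycloaddition of 1-alkoxy-1-silyloxy-3-alkoxybutadienes (Brassard-type and Chan-type dienes) with acetylenic esters to give resorcylates, here applied to a 2,4-dialkylated diene and an enyne ester. Ring A is closed by this intermolecular [4+2] cycloaddition, which forms the C6–C1 and C3–C2 bonds (target numbering) in one operation. The two sp3 carbons of 10 are flattened on aromatisation, so no stereocentre has to be controlled, and the E alkene of the styryl group is not involved. The step needs regioselectivity and site selectivity: the largest HOMO coefficient of the diene at C4 and the largest LUMO coefficient of the ynoate at the β-carbon give the polarity-matched orientation, attack at the remote styryl terminus leads to no six-membered ring, and the unactivated prenyl and styryl alkenes are far poorer dienophiles than the conjugated alkyne. The outward (3Z) C4 chain keeps the s-cis conformer accessible, and the hydrolytic work-up makes the ketal carbon end as the free C3 phenol and the enol ether oxygen as the C5 methyl ether.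

Step 7
Reactants: 11 methyl 2-hydroxy-4-methoxy-3,5-bis(3-methylbut-2-enyl)-6-[(E)-2-phenylethenyl]benzoate
Product: 12 2-hydroxy-4-methoxy-3,5-bis(3-methylbut-2-enyl)-6-[(E)-2-phenylethenyl]benzoic acid
Conditions: KOH (excess), MeOH/H2O, 80 °C, argon; then cold 1 M HCl to pH 3, 0 °C
Reagents that add atoms: potassium hydroxide, [K+].[OH-]
Why: Saponification (acyl–oxygen cleavage by hydroxide) of the di-ortho-substituted salicylate is slow but feasible on heating, as for other 6-substituted 2-hydroxy-4-alkoxybenzoates, and the cold, brief acidification avoids acid-catalysed closure of the ortho-prenyl phenol to a chroman.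

Step 8
Reactants: 12 2-hydroxy-4-methoxy-3,5-bis(3-methylbut-2-enyl)-6-[(E)-2-phenylethenyl]benzoic acid
Product: 13 chiricanine C, 3-methoxy-2,4-bis(3-methylbut-2-enyl)-5-[(E)-2-phenylethenyl]phenol
Conditions: toluene, 110 °C, argon
Reagents that add atoms: none
Why: Thermal protodecarboxylation of an ortho-hydroxy, para-alkoxy benzoic acid (ipso protonation, then loss of CO2) is facile near this temperature, as for related 2-hydroxy-4-alkoxy-6-alkylbenzoic acids, and leaves the E stilbene and both prenyl groups untouched.

**Compound list**

1 | methyl acetoacetate (methyl 3-oxobutanoate) | CC(=O)CC(=O)OC | starting material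
2 | prenyl bromide (1-bromo-3-methylbut-2-ene) | CC(C)=CCBr | starting material
3 | methyl 7-methyl-3-oxooct-6-enoate | COC(=O)CC(=O)CCC=C(C)C | intermediate
4 | methyl 7-methyl-2-(3-methylbut-2-enyl)-3-oxooct-6-enoate (racemic) | COC(=O)C(CC=C(C)C)C(=O)CCC=C(C)C | intermediate
5 | methyl (2E)-3-methoxy-7-methyl-2-(3-methylbut-2-enyl)octa-2,6-dienoate | COC(=O)/C(CC=C(C)C)=C(OC)\CCC=C(C)C | intermediate
6 | [(3Z)-1,3-dimethoxy-7-methyl-2-(3-methylbut-2-enyl)octa-1,3,6-trienyl]oxy-trimethylsilane (ketene acetal geometry unassigned) | COC(O[Si](C)(C)C)=C(CC=C(C)C)/C(OC)=C/CC=C(C)C | intermediate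
7 | methyl propiolate (methyl prop-2-ynoate) | C#CC(=O)OC | starting material
8 | (E)-β-bromostyrene | Br/C=C/c1ccccc1 | starting material
9 | methyl (E)-5-phenylpent-4-en-2-ynoate | COC(=O)C#C/C=C/c1ccccc1 | intermediate
10 | methyl 4,6-dimethoxy-3,5-bis(3-methylbut-2-enyl)-2-[(E)-2-phenylethenyl]-6-(trimethylsilyloxy)cyclohexa-1,4-diene-1-carboxylate (diastereomer mixture, not isolated) | COC(=O)C1=C(/C=C/c2ccccc2)C(CC=C(C)C)C(OC)=C(CC=C(C)C)C1(OC)O[Si](C)(C)C | intermediate
11 | methyl 2-hydroxy-4-methoxy-3,5-bis(3-methylbut-2-enyl)-6-[(E)-2-phenylethenyl]benzoate | COC(=O)c1c(O)c(CC=C(C)C)c(OC)c(CC=C(C)C)c1/C=C/c1ccccc1 | intermediate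
12 | 2-hydroxy-4-methoxy-3,5-bis(3-methylbut-2-enyl)-6-[(E)-2-phenylethenyl]benzoic acid | OC(=O)c1c(O)c(CC=C(C)C)c(OC)c(CC=C(C)C)c1/C=C/c1ccccc1 | intermediate
13 | chiricanine C, 3-methoxy-2,4-bis(3-methylbut-2-enyl)-5-[(E)-2-phenylethenyl]phenol | COc1c(CC=C(C)C)c(O)cc(/C=C/c2ccccc2)c1CC=C(C)C | target

**Step count and risks**

Total step count: 8. Longest linear sequence: 7 steps (steps 1, 2, 3, 4, 6, 7, 8); step 5 is a one-step branch.

Steps most likely to fail:

1. Step 6. The cycloaddition between a fully substituted, hindered diene and a β-substituted ynoate may be too slow, so that the diene decays (hydrolysis, silyl migration) before it reacts. Addition may also be misdirected toward the styryl terminus, or silanol may be lost in place of methanol during aromatisation. Fallback: the same two bonds are made one at a time by polar chemistry, setting out from enol ether 5 and ynoate 9 and returning at salicylate 11. The lithium dienolate of 5 (LiN(i-Pr)2, THF, −78 °C) would add to 9 in a vinylogous Michael reaction through its γ-carbon, the α-carbon being blocked by its prenyl group. An AcOH quench should give the open-chain diester dimethyl 5-methoxy-4,6-bis(3-methylbut-2-enyl)-3-[(E)-2-phenylethenyl]hepta-2,5-dienedioate F1. NaOMe in MeOH (rt to 50 °C) would then remove the doubly allylic C4–H, and the extended enolate closes ring A by Dieckmann-type attack of the ynoate-derived α-carbon on the other ester. Loss of methoxide and enolisation give 11. The alternative closure through the prenyl-bearing carbon leads to a non-aromatisable β-keto ester that can revert, so the arene should be the thermodynamic sink. This is a Staunton–Weinreb-type Michael–Claisen annulation run in two operations.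

2. Step 7. Hydroxide attack at the carbonyl shielded by the ortho hydroxyl and ortho styryl groups may be too slow, and forcing the temperature invites base-mediated migration of the prenyl double bonds into conjugation with the ring. Fallback: the ester is changed to one that is cleaved away from the hindered carbonyl, setting out from bromide 8 and diene 6 and returning at acid 12. Propiolic acid and 2-(trimethylsilyl)ethanol (DCC, CH2Cl2, 0 °C) give 2-trimethylsilylethyl prop-2-ynoate F2. Sonogashira coupling with 8 under the conditions of step 5 gives 2-trimethylsilylethyl (E)-5-phenylpent-4-en-2-ynoate F3. Cycloaddition with 6 as in step 6 passes through the silyl methyl ketal cycloadduct 2-trimethylsilylethyl 4,6-dimethoxy-3,5-bis(3-methylbut-2-enyl)-2-[(E)-2-phenylethenyl]-6-(trimethylsilyloxy)cyclohexa-1,4-diene-1-carboxylate F4 (not isolated) to 2-trimethylsilylethyl 2-hydroxy-4-methoxy-3,5-bis(3-methylbut-2-enyl)-6-[(E)-2-phenylethenyl]benzoate F5. Bu4NF in THF at rt then attacks silicon and releases acid 12 by β-elimination, with a cold dilute HCl work-up.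

3. Step 3. C-methylation may compete and give a quaternary α-carbon, or the 2Z enol ether may form, whose C4 methylene is anti to the ester and resists deprotonation in step 4. Fallback: the order of O-methylation and α-prenylation is reversed, setting out from keto ester 3 (with bromide 2) and returning at diene 6. O-methylation of 3 (NaH, DMPU, Me2SO4), which is the well-behaved α-unsubstituted case, gives methyl (2E)-3-methoxy-7-methylocta-2,6-dienoate F6. Its lithium dienolate (LiN(i-Pr)2, THF, −78 °C) is alkylated by 2 at the α-carbon, the usual site for alkyl halides. This gives the deconjugated ester methyl (3Z)-3-methoxy-7-methyl-2-(3-methylbut-2-enyl)octa-3,6-dienoate F7, with the C3=C4 geometry already set. Deprotonation of its acidic α-hydrogen (LiN(i-Pr)2, −78 °C) and Me3SiCl then give 6 directly.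

**Further compounds**

F1 | step 6 | dimethyl 5-methoxy-4,6-bis(3-methylbut-2-enyl)-3-[(E)-2-phenylethenyl]hepta-2,5-dienedioate (ring-alkene geometries unassigned) | COC(=O)C=C(/C=C/c1ccccc1)C(CC=C(C)C)C(OC)=C(CC=C(C)C)C(=O)OC
F2 | step 7 | 2-trimethylsilylethyl prop-2-ynoate | C#CC(=O)OCC[Si](C)(C)C
F3 | step 7 | 2-trimethylsilylethyl (E)-5-phenylpent-4-en-2-ynoate | C[Si](C)(C)CCOC(=O)C#C/C=C/c1ccccc1
F4 | step 7 | 2-trimethylsilylethyl 4,6-dimethoxy-3,5-bis(3-methylbut-2-enyl)-2-[(E)-2-phenylethenyl]-6-(trimethylsilyloxy)cyclohexa-1,4-diene-1-carboxylate | C[Si](C)(C)CCOC(=O)C1=C(/C=C/c2ccccc2)C(CC=C(C)C)C(OC)=C(CC=C(C)C)C1(OC)O[Si](C)(C)C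
F5 | step 7 | 2-trimethylsilylethyl 2-hydroxy-4-methoxy-3,5-bis(3-methylbut-2-enyl)-6-[(E)-2-phenylethenyl]benzoate | C[Si](C)(C)CCOC(=O)c1c(O)c(CC=C(C)C)c(OC)c(CC=C(C)C)c1/C=C/c1ccccc1
F6 | step 3 | methyl (2E)-3-methoxy-7-methylocta-2,6-dienoate | COC(=O)/C=C(OC)\CCC=C(C)C
F7 | step 3 | methyl (3Z)-3-methoxy-7-methyl-2-(3-methylbut-2-enyl)octa-3,6-dienoate (racemic) | COC(=O)C(CC=C(C)C)/C(OC)=C/CC=C(C)C
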